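**Plan**
Retrosynthesis: the aryl ketone goes back to a silyl-protected benzylic carbinol, the C6–allyl bond is cut next, then the ring is cut at C4–C5 and C2=C3. This releases C3–C4 as methoxyacetaldehyde and leaves the α-methylene methyl ketone C5H2=C6(R)–C1(=O)–C2H3, which is traced back to veratraldehyde.
Enabling feature: in the 4-methoxycyclohex-2-en-1-one ring, C5 is β and C2 is α to the C1 ketone, while C4 and C3 are the α-carbon and carbonyl carbon of an aldehyde. An enamine Michael addition (C4 to C5) and an aldol condensation (C2 to C3) can therefore run in one pot.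
Forward: crotylation, silylation, Wacker oxidation, enol triflate and Stille acetylation build the chain; the domino Michael/aldol step forms the ring; C6 allylation and desilylation/oxidation finish.
Stereochemistry: the side-chain C–Me centre comes from the crotylation ligand, C4 from the prolinol ether catalyst, and quaternary C6 from allylation anti to the C4 methoxy group; the carbinol centre is sacrificial.

Key step: step 6

Remark: the sense of induction of the (S)-SEGPHOS iridium catalyst (step 1) and of the (S)-prolinol silyl ether (step 6) is assigned from the usual transition-state models; if either proves opposite, the antipodal ligand or catalyst is used with no other change.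

Step 1
Reactants: 1 3,4-dimethoxybenzaldehyde; 2 but-3-en-2-yl acetate (racemic)
Product: 3 (1S,2S)-1-(3,4-dimethoxyphenyl)-2-methylbut-3-en-1-ol
Conditions: [Ir(cod)Cl]2 (2.5 mol%), (S)-SEGPHOS (5 mol%), 4-cyano-3-nitrobenzoic acid (10 mol%), Cs2CO3 (20 mol%), i-PrOH (2 equiv), THF, 90 °C
Reagents that add atoms: none
Why: Iridium-catalysed transfer-hydrogenative carbonyl crotylation, in which the π-crotyl iridium species formed from 2 adds to 1 through a closed chair-like transition state with isopropanol as terminal reductant, should give the anti adduct with both centres set by the ligand, C2 (S) being the one carried to the target.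

Step 2
Reactants: 3 (1S,2S)-1-(3,4-dimethoxyphenyl)-2-methylbut-3-en-1-ol
Product: 4 tert-butyl{[(1S,2S)-1-(3,4-dimethoxyphenyl)-2-methylbut-3-en-1-yl]oxy}dimethylsilane
Conditions: TBSCl, imidazole, DMF, rt
Reagents that add atoms: tert-butyldimethylsilyl chloride, CC(C)(C)[Si](C)(C)Cl
Why: Standard silylation of a secondary benzylic alcohol, which masks the future aryl ketone so that its α-centre is not enolisable in steps 4 to 7.

Step 3
Reactants: 4 tert-butyl{[(1S,2S)-1-(3,4-dimethoxyphenyl)-2-methylbut-3-en-1-yl]oxy}dimethylsilane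
Product: 5 (3R,4S)-4-{[tert-butyl(dimethyl)silyl]oxy}-4-(3,4-dimethoxyphenyl)-3-methylbutan-2-one
Conditions: PdCl2 (10 mol%), CuCl (1 equiv), O2 (1 atm), DMF/H2O 7:1, rt
Reagents that add atoms: water, O
Why: Wacker oxidation (Markovnikov hydroxypalladation of the terminal alkene, then β-hydride elimination) should give the methyl ketone without touching either stereocentre.

Step 4
Reactants: 5 (3R,4S)-4-{[tert-butyl(dimethyl)silyl]oxy}-4-(3,4-dimethoxyphenyl)-3-methylbutan-2-one
Product: 6 (3R,4S)-4-{[tert-butyl(dimethyl)silyl]oxy}-4-(3,4-dimethoxyphenyl)-3-methylbut-1-en-2-yl trifluoromethanesulfonate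
Conditions: KN(SiMe3)2, THF, −78 °C; then PhNTf2, −78 to 0 °C
Reagents that add atoms: N-phenylbis(trifluoromethanesulfonimide), O=S(=O)(N(c1ccccc1)S(=O)(=O)C(F)(F)F)C(F)(F)F
Why: Kinetic deprotonation at the unhindered methyl group (not at the tertiary α-carbon, so neither epimerisation nor β-elimination of silanolate) followed by O-sulfonylation should give the 1,1-disubstituted enol triflate.

Step 5
Reactants: 6 (3R,4S)-4-{[tert-butyl(dimethyl)silyl]oxy}-4-(3,4-dimethoxyphenyl)-3-methylbut-1-en-2-yl trifluoromethanesulfonate; 7 tributyl(1-ethoxyethenyl)stannane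
Product: 9 (4S,5S)-5-{[tert-butyl(dimethyl)silyl]oxy}-5-(3,4-dimethoxyphenyl)-4-methyl-3-methylidenepentan-2-one, via ethoxy diene 8 (not isolated)
Conditions: Pd(PPh3)4 (5 mol%), LiCl (3 equiv), THF, 65 °C; then aq. oxalic acid, THF, 0 °C
Reagents that add atoms: water, O
Why: Stille coupling of the enol triflate with the α-ethoxyvinyl stannane (an acetyl anion equivalent) and mild hydrolysis of the resulting enol ether should give the α-methylene methyl ketone.

Step 6
Reactants: 9 (4S,5S)-5-{[tert-butyl(dimethyl)silyl]oxy}-5-(3,4-dimethoxyphenyl)-4-methyl-3-methylidenepentan-2-one; 10 methoxyacetaldehyde (freshly distilled, 3 equiv)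
Product: 12 (4R)-6-[(1S,2S)-1-{[tert-butyl(dimethyl)silyl]oxy}-1-(3,4-dimethoxyphenyl)propan-2-yl]-4-methoxycyclohex-2-en-1-one (C6 epimers), via keto aldehyde 11 (not isolated)
Conditions: (S)-2-[diphenyl(trimethylsilyloxy)methyl]pyrrolidine (20 mol%), ethyl 3,4-dihydroxybenzoate (20 mol%), neat, 4 °C; then excess 10 evaporated, LiOH·H2O (0.2 equiv), i-PrOH, 0 °C to rt, same flask
Reagents that add atoms: none
Why: Methoxyacetaldehyde condenses with the secondary amine to an E-enamine whose β-carbon (future C4) adds to the terminal methylene (future C5) of the hydrogen-bond-activated enone, and hydrolysis releases keto aldehyde 11 and the catalyst; lithium hydroxide then enolises the methyl ketone toward C2, which attacks the aldehyde carbon (C3) and loses water to give the conjugated enone. The closest known reaction type is the amine-catalysed Michael addition of aldehydes to vinyl ketones followed by aldol cyclodehydration to 4-substituted cyclohexenones, a Robinson-type annulation with the aldehyde as donor. The single ring closes in the 6-(enolendo)-exo-trig aldol mode, the only other closures open to 11 being four-membered. The new C4 stereocentre is set by the catalyst, whose diphenyl(silyloxy)methyl group shields one face of the enamine so that the enone approaches from the other (4R expected), while C6 forms as a mixture that is erased in step 7. The step needs cross-reaction over self-aldolisation of the aldehyde, which the excess of 10 and the irreversible Michael step should secure, and retention of the C4 configuration, which should hold because the α-branched aldehyde 11 re-forms an enamine only slowly and cyclises fast. The side-chain centres cannot epimerise here because, with the carbinol silylated, neither is α to a carbonyl group.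

Step 7
Reactants: 12 (4R)-6-[(1S,2S)-1-{[tert-butyl(dimethyl)silyl]oxy}-1-(3,4-dimethoxyphenyl)propan-2-yl]-4-methoxycyclohex-2-en-1-one (C6 epimers); 13 allyl bromide
Product: 14 (4R,6R)-6-[(1S,2S)-1-{[tert-butyl(dimethyl)silyl]oxy}-1-(3,4-dimethoxyphenyl)propan-2-yl]-4-methoxy-6-(prop-2-en-1-yl)cyclohex-2-en-1-one
Conditions: LiN(i-Pr)2, THF, −78 °C; then allyl bromide, DMPU, −78 to −20 °C
Reagents that add atoms: none
Why: Enolate alkylation, in which kinetic α'-deprotonation gives the cross-conjugated lithium dienolate that should be allylated at C6 on the face anti to the C4 methoxy group, the side chain (held by allylic 1,3-strain with its methyl group on that same face) reinforcing this, so that the quaternary centre forms as 6R.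

Step 8
Reactants: 14 (4R,6R)-6-[(1S,2S)-1-{[tert-butyl(dimethyl)silyl]oxy}-1-(3,4-dimethoxyphenyl)propan-2-yl]-4-methoxy-6-(prop-2-en-1-yl)cyclohex-2-en-1-one
Product: 15 (4R,6R)-6-[(1S,2S)-1-(3,4-dimethoxyphenyl)-1-hydroxypropan-2-yl]-4-methoxy-6-(prop-2-en-1-yl)cyclohex-2-en-1-one
Conditions: HF·pyridine, pyridine, THF, 0 °C to rt
Reagents that add atoms: none
Why: Fluoride cleavage of the silyl ether under buffered, non-basic conditions should leave the γ-methoxy enone, the allyl group and the quaternary centre untouched.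

Step 9
Reactants: 15 (4R,6R)-6-[(1S,2S)-1-(3,4-dimethoxyphenyl)-1-hydroxypropan-2-yl]-4-methoxy-6-(prop-2-en-1-yl)cyclohex-2-en-1-one
Product: 16 (4R,6R)-6-[(2S)-1-(3,4-dimethoxyphenyl)-1-oxopropan-2-yl]-4-methoxy-6-(prop-2-en-1-yl)cyclohex-2-en-1-one
Conditions: Dess–Martin periodinane, CH2Cl2, 0 °C to rt
Reagents that add atoms: none
Why: Dess–Martin oxidation of the benzylic alcohol under neutral conditions should give the aryl ketone without epimerising the adjacent methyl-bearing centre, whose hydrogen becomes enolisable only at this last stage.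

**Compound list**
1 | 3,4-dimethoxybenzaldehyde | COc1ccc(C=O)cc1OC | starting material
2 | but-3-en-2-yl acetate (racemic) | C=CC(C)OC(C)=O | starting material
3 | (1S,2S)-1-(3,4-dimethoxyphenyl)-2-methylbut-3-en-1-ol | C=C[C@H](C)[C@H](O)c1ccc(OC)c(OC)c1 | intermediate
4 | tert-butyl{[(1S,2S)-1-(3,4-dimethoxyphenyl)-2-methylbut-3-en-1-yl]oxy}dimethylsilane | C=C[C@H](C)[C@H](O[Si](C)(C)C(C)(C)C)c1ccc(OC)c(OC)c1 | intermediate
5 | (3R,4S)-4-{[tert-butyl(dimethyl)silyl]oxy}-4-(3,4-dimethoxyphenyl)-3-methylbutan-2-one | CC(=O)[C@H](C)[C@H](O[Si](C)(C)C(C)(C)C)c1ccc(OC)c(OC)c1 | intermediate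
6 | (3R,4S)-4-{[tert-butyl(dimethyl)silyl]oxy}-4-(3,4-dimethoxyphenyl)-3-methylbut-1-en-2-yl trifluoromethanesulfonate | C=C(OS(=O)(=O)C(F)(F)F)[C@H](C)[C@H](O[Si](C)(C)C(C)(C)C)c1ccc(OC)c(OC)c1 | intermediate
7 | tributyl(1-ethoxyethenyl)stannane | CCCC[Sn](CCCC)(CCCC)C(=C)OCC | starting material
8 | tert-butyl{[(1S,2S)-1-(3,4-dimethoxyphenyl)-4-ethoxy-2-methyl-3-methylidenepent-4-en-1-yl]oxy}dimethylsilane | C=C(OCC)C(=C)[C@H](C)[C@H](O[Si](C)(C)C(C)(C)C)c1ccc(OC)c(OC)c1 | intermediate
9 | (4S,5S)-5-{[tert-butyl(dimethyl)silyl]oxy}-5-(3,4-dimethoxyphenyl)-4-methyl-3-methylidenepentan-2-one | CC(=O)C(=C)[C@H](C)[C@H](O[Si](C)(C)C(C)(C)C)c1ccc(OC)c(OC)c1 | intermediate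
10 | methoxyacetaldehyde | COCC=O | starting material
11 | (2R,5S,6S)-4-acetyl-6-{[tert-butyl(dimethyl)silyl]oxy}-6-(3,4-dimethoxyphenyl)-2-methoxy-5-methylhexanal (C4 epimers) | CC(=O)C(C[C@@H](OC)C=O)[C@H](C)[C@H](O[Si](C)(C)C(C)(C)C)c1ccc(OC)c(OC)c1 | intermediate
12 | (4R)-6-[(1S,2S)-1-{[tert-butyl(dimethyl)silyl]oxy}-1-(3,4-dimethoxyphenyl)propan-2-yl]-4-methoxycyclohex-2-en-1-one (C6 epimers) | O=C1C=C[C@H](OC)CC1[C@H](C)[C@H](O[Si](C)(C)C(C)(C)C)c1ccc(OC)c(OC)c1 | intermediate
13 | allyl bromide | C=CCBr | starting material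
14 | (4R,6R)-6-[(1S,2S)-1-{[tert-butyl(dimethyl)silyl]oxy}-1-(3,4-dimethoxyphenyl)propan-2-yl]-4-methoxy-6-(prop-2-en-1-yl)cyclohex-2-en-1-one | C=CC[C@]1([C@H](C)[C@H](O[Si](C)(C)C(C)(C)C)c2ccc(OC)c(OC)c2)C[C@@H](OC)C=CC1=O | intermediate
15 | (4R,6R)-6-[(1S,2S)-1-(3,4-dimethoxyphenyl)-1-hydroxypropan-2-yl]-4-methoxy-6-(prop-2-en-1-yl)cyclohex-2-en-1-one | C=CC[C@]1([C@H](C)[C@H](O)c2ccc(OC)c(OC)c2)C[C@@H](OC)C=CC1=O | intermediate
16 | (4R,6R)-6-[(2S)-1-(3,4-dimethoxyphenyl)-1-oxopropan-2-yl]-4-methoxy-6-(prop-2-en-1-yl)cyclohex-2-en-1-one | C=CC[C@]1([C@H](C)C(=O)c2ccc(OC)c(OC)c2)C[C@@H](OC)C=CC1=O | target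

Total step count: 9. Longest linear sequence: 9 steps (from 1).

**Steps most likely to fail**

Step 6. The enamine may add too slowly to the α-branched enone, so that self-aldolisation of methoxyacetaldehyde takes over, or the C4 configuration may erode during the basic ring closure. The fallback sets out from 9 and 10 and comes back to the route at 14. Methoxyacetaldehyde is silylated (Me3SiCl, Et3N, DMF) to [(2-methoxyethenyl)oxy]trimethylsilane F1. A TiCl4-mediated Mukaiyama–Michael addition of this to 9 (CH2Cl2, −78 °C) would give the keto aldehyde F2 as a mixture at C2 and C4. LiOH in i-PrOH would close it to the cyclohexenone F3 as a mixture at C4 and C6. Allylation as in step 7 should place the allyl group anti to the methoxy group in each C4 epimer, and the unwanted (4S,6S) diastereomer F4 is removed by chromatography, which is possible because the side-chain centres are fixed, leaving 14.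

Step 7. Facial selectivity may be poor, or O-allylation or γ-deprotonation may compete in the alkylation of the hindered tetrasubstituted enolate. The fallback sets out from 12 and comes back at 14. KN(SiMe3)2 and allyl chloroformate (THF, −78 °C) would give the allyl dienyl carbonate F5. Pd2(dba)3 with (S)-t-Bu-PHOX (antipode matched to the substrate bias) in toluene at rt would then effect a decarboxylative Tsuji allylation, in which the enolate is formed regiospecifically under neutral conditions and the face of attack is under ligand control.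

Step 5. The 1,1-disubstituted double bond may migrate to the tetrasubstituted position, or the benzylic silyl ether may be lost, during coupling and enol ether hydrolysis. The fallback sets out from 5 and comes back at 9. Condensation with 2,4,6-triisopropylbenzenesulfonohydrazide (MeOH, rt) would give the sulfonylhydrazone F6. A Shapiro reaction (n-BuLi, 2.2 equiv, THF, −78 to 0 °C) would give the vinyllithium F7, which is acylated with N-methoxy-N-methylacetamide at −78 °C to give 9 without palladium or acid.

**Further compounds**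
F1 | step 6 | [(2-methoxyethenyl)oxy]trimethylsilane | COC=CO[Si](C)(C)C
F2 | step 6 | (5S,6S)-4-acetyl-6-{[tert-butyl(dimethyl)silyl]oxy}-6-(3,4-dimethoxyphenyl)-2-methoxy-5-methylhexanal (mixture at C2/C4) | CC(=O)C(CC(OC)C=O)[C@H](C)[C@H](O[Si](C)(C)C(C)(C)C)c1ccc(OC)c(OC)c1
F3 | step 6 | 6-[(1S,2S)-1-{[tert-butyl(dimethyl)silyl]oxy}-1-(3,4-dimethoxyphenyl)propan-2-yl]-4-methoxycyclohex-2-en-1-one (mixture at C4/C6) | O=C1C=CC(OC)CC1[C@H](C)[C@H](O[Si](C)(C)C(C)(C)C)c1ccc(OC)c(OC)c1
F4 | step 6 | (4S,6S)-6-[(1S,2S)-1-{[tert-butyl(dimethyl)silyl]oxy}-1-(3,4-dimethoxyphenyl)propan-2-yl]-4-methoxy-6-(prop-2-en-1-yl)cyclohex-2-en-1-one | C=CC[C@@]1([C@H](C)[C@H](O[Si](C)(C)C(C)(C)C)c2ccc(OC)c(OC)c2)C[C@H](OC)C=CC1=O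
F5 | step 7 | (4R)-2-[(1S,2S)-1-{[tert-butyl(dimethyl)silyl]oxy}-1-(3,4-dimethoxyphenyl)propan-2-yl]-4-methoxycyclohexa-1,5-dien-1-yl prop-2-en-1-yl carbonate | C=CCOC(=O)OC1=C([C@H](C)[C@H](O[Si](C)(C)C(C)(C)C)c2ccc(OC)c(OC)c2)C[C@@H](OC)C=C1
F6 | step 5 | N'-[(3S,4S)-4-{[tert-butyl(dimethyl)silyl]oxy}-4-(3,4-dimethoxyphenyl)-3-methylbutan-2-ylidene]-2,4,6-tri(propan-2-yl)benzenesulfonohydrazide | CC(=NNS(=O)(=O)c1c(C(C)C)cc(C(C)C)cc1C(C)C)[C@H](C)[C@H](O[Si](C)(C)C(C)(C)C)c1ccc(OC)c(OC)c1
F7 | step 5 | [(3S,4S)-4-{[tert-butyl(dimethyl)silyl]oxy}-4-(3,4-dimethoxyphenyl)-3-methylbut-1-en-2-yl]lithium | [Li]C(=C)[C@H](C)[C@H](O[Si](C)(C)C(C)(C)C)c1ccc(OC)c(OC)c1
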